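- Set Saturday's run beside Monday's. Both take 1 equiv of G, yet Saturday's, at 31 mM of Q, reads E 26.7% on Z 74.1% at 12.0 h, and Monday's, at 16 mM, reads E 19.7% on Z 78.5% at 15.0 h.

| flask | Q | G | remark | time |
|---|---|---|---|---|
| Saturday's | 31 mM | 1 equiv | run made earlier |  |
| Monday's | 16 mM | 1 equiv | run made earlier |  |
| Tuesday's | 23 mM | 1 equiv | run made earlier |  |
| cedar | 31 mM | 1.00 equiv (in portions, 4, over 8.0 h) | first portion at the start, last at 8.0 h | 20 h |
| birch | 31 mM | 1.00 equiv (fed, over 8.0 h) | all else is in the flask from the start; the feed brings no volume worth counting | 20 h |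
| alder | 31 mM | 1.00 equiv | everything together at the start | 20 h |
| elm | 31 mM (fed, over 8.0 h) | 1.00 equiv | all else is in the flask from the start; the feed brings no volume worth counting | 20 h |

| run | time / h | Z / % | E / % |
|---|---|---|---|
| Saturday's | 1.00 | 61.9 | 14.6 |
| Saturday's | 1.50 | 67.2 | 16.4 |
| Saturday's | 2.50 | 71.3 | 18.8 |
| Saturday's | 4.00 | 73.7 | 21.8 |
| Saturday's | 8.00 | 72.8 | 24.1 |
| Saturday's | 12.0 | 74.1 | 26.7 |
| Monday's | 1.33 | 57.9 | 8.7 |
| Monday's | 2.00 | 63.9 | 10.1 |
| Monday's | 4.00 | 73.0 | 14.0 |
| Monday's | 6.00 | 75.5 | 16.1 |
| Monday's | 10.0 | 77.1 | 17.7 |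
| Monday's | 15.0 | 78.5 | 19.7 |
| Tuesday's | 1.00 | 58.5 | 10.7 |
| Tuesday's | 3.00 | 71.4 | 16.7 |
| Tuesday's | 6.00 | 75.3 | 20.7 |
| Tuesday's | 8.00 | 75.1 | 21.0 |
| Tuesday's | 12.0 | 75.8 | 22.3 |
| Tuesday's | 15.0 | 76.3 | 22.9 |

(each reading ± 0.5 percentage points)

- percent here means Q units held: one Z counts as two
- a reading or a percentage of E counts all its forms, free or not

- the flask with the highest amount of Z, in percent of the Q charged ("all alike" if they lie within 1.5 percentage points) (cedar / birch / alder / elm / all alike)
- final Z, as a percentage of the Q charged, in cedar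
- final Z, as a percentage of the Q charged, in birch
- final Z, as a percentage of the Q charged, in alder
- final Z, as a percentage of the Q charged, in elm

- Call E over Z, both in Q units, the split (a selectivity factor). Saturday's 0.360 is larger than Monday's 0.251.
- Treat Z as taking two Q and E as taking one Q with G to a power n. The split then follows G^n/Q, and at equal fractions of the charge it grows with the charge to the power n minus one.
- Read the G power, the exponent on the G fraction in the split, as n = 1.55, a reading under the scatter of 0.5 percentage points.
- Take alder as a repeat of Saturday's recipe, so expect Z near 74.1%.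
- Compare times for birch. Saturday's unconverted Q falls to 23.5% of the charge in 1.00 h, a span shorter than the feed. At that hour birch holds at most 12.5% of its G, which, set against a full charge, scales G^n by 0.0401.
- Place cedar next, since it starts with 25.0% of its G, more than birch has been fed by 1.00 h.
- Solve elm at both ends. Where Z takes the feed, the Q fraction goes as the square root of the feed rate, whatever G is, so multiplying G by f multiplies the split by f^n. Where E takes the feed, Q also falls as G^n, so the split grows by the square of f^n. Between the ends, expect a growth between f^n and its square.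
- Rank birch, cedar, alder, elm by this reckoning. The forecast gives the same order, with birch first: cedar 85%, birch 89%, alder 74.5%, elm 62%, on the ground “Slow G keeps G/Q low, so birch should be best”.

    Q + G → E, rate k1*[Q]*[G]^1.5 (k = 0.0170 /M^1.5/s)
    X ⇌ E, rate k2*(cs2 - [E]) while solid is left; crystals form when [E] > cs2 (solubility = 1.60 mM, k = 0.00970 /s)
    2 Q → Z (k = 0.0110 /M/s)

- Birch gives the most Z: 92.1%, against cedar 90.4%, which stands 5.4 points above the forecast, alder 73.9% and elm 59.6%. In elm, Q goes to E at 0.55 of its rate to Z at 5.11 h, during the feed, and at 8.2 of that rate at 20.0 h, after it. Elm ends with a split of 0.666. For elm's neighbour with 2.50 equiv of G, f^n and its square reckon splits of 2.75 and 11.3; that flask ends with Z 17.9%, between the two at a split of 4.58.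

The data were computed from invented constants, noise included.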